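The C8–C8a bond of the carbocycle is made last, on a fully substituted pyridine, by a decarboxylative radical cyclisation of Minisci type. The step exploits that C8a, the pyridine carbon beside N1, is the only ring position still bearing hydrogen and lies a six-membered ring away from a C8 radical tethered through C4a–C5–C6–C7. In one operation CO2 is expelled, C8–C8a is formed and the tetrahydroquinoline is complete, with the preset C5 stereocentre untouched. The precursor is the (5R)-5-pyridyltridecanoic acid 18, whose pyridine carries the benzyloxy (future C4), methoxy (C3) and benzyloxymethyl (C2) groups; C5 comes from a rhodium/BINAP conjugate addition.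

Key step: step 12

Remarks on the chemistry
- Target numbering is used for the bicycle (N1, C2, C3, C4, C4a, C5–C8, C8a). C5 is R in the target. The same spatial arrangement is R in every compound from 13 to 24, because the ring carbon outranks the carbonyl-side (later C6-side) chain, which outranks octyl. Acid 18 and pyridine 21 map atom for atom onto the target (acid C2 becomes C8, the pyridine CH becomes C8a), so their structures need no correction.
- Assumption: with (S)-BINAP the aryl group is delivered to the α-si face of the E-enoate, as in the accepted model for this catalyst; this corresponds to 3R in 13. The enantiomeric purity of 13 is to be checked before it is carried on.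
- Bromine is placed on C5 at the 4-pyridone stage, where C5 is the only nucleophilic carbon. On a 3,4-dialkoxypyridine, C6 (para to the 3-methoxy group) would compete.
- Acid 18 is activated in the flask as a redox-active ester, so the C8 radical is made reductively at room temperature. Two benzyl ethers and a 4-benzyloxypyridinium are poorly matched to hot aqueous persulfate/silver.
- The N-methoxy group is made by O-methylation of the N-hydroxypyridone obtained after hydrogenolysis.
- Ethyl (E)-undec-2-enoate is made in one step from nonanal so that the route does not depend on its supply.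

Step 1
Reactants: 1 3-methoxy-2-methylpyridin-4(1H)-one
Product: 2 5-bromo-3-methoxy-2-methylpyridin-4(1H)-one
Conditions: NBS (1.05 equiv), DMF, 0 °C → rt
Reagents that add atoms: N-bromosuccinimide, O=C1CCC(=O)N1Br
Why: Electrophilic bromination of the 4-pyridone (a vinylogous amide) can only go to C5, the one free carbon α to the carbonyl and β to nitrogen, so the regiochemistry is fixed at this stage.

Step 2
Reactants: 2 5-bromo-3-methoxy-2-methylpyridin-4(1H)-one
Product: 3 5-bromo-4-chloro-3-methoxy-2-methylpyridine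
Conditions: POCl3 (neat), 90 °C; cold aq. NaOH work-up
Reagents that add atoms: phosphoryl chloride, O=P(Cl)(Cl)Cl
Why: Deoxychlorination of a 4-pyridone proceeds by O-phosphorylation and addition–elimination of chloride at C4, while the bromide at the β-position does not exchange.

Step 3
Reactants: 3 5-bromo-4-chloro-3-methoxy-2-methylpyridine
Product: 4 5-bromo-4-chloro-3-methoxy-2-methylpyridine 1-oxide
Conditions: mCPBA (1.3 equiv), CH2Cl2, rt
Reagents that add atoms: 3-chloroperoxybenzoic acid, OOC(=O)c1cccc(Cl)c1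
Why: Peracid N-oxidation at the pyridine nitrogen, the only nucleophilic site, activates C4 for substitution and prepares the 2-methyl group for rearrangement.

Step 4
Reactants: 4 5-bromo-4-chloro-3-methoxy-2-methylpyridine 1-oxide
Product: 5 4-(benzyloxy)-5-bromo-3-methoxy-2-methylpyridine 1-oxide
Conditions: BnOH (1.2 equiv), NaH (1.2 equiv), THF, 0 °C → 40 °C
Reagents that add atoms: benzyl alcohol, OCc1ccccc1
Why: Nucleophilic aromatic substitution by sodium benzyloxide takes place at C4, para to the N-oxide, through a Meisenheimer adduct, whereas the unactivated C5 bromide is kept.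

Step 5
Reactants: 5 4-(benzyloxy)-5-bromo-3-methoxy-2-methylpyridine 1-oxide
Product: 7 [4-(benzyloxy)-5-bromo-3-methoxypyridin-2-yl]methanol, via picolyl trifluoroacetate 6 (not isolated)
Conditions: (CF3CO)2O (2.5 equiv), CH2Cl2, 0 °C → rt; then MeOH, rt; aq. NaHCO3 work-up
Reagents that add atoms: trifluoroacetic anhydride, O=C(OC(=O)C(F)(F)F)C(F)(F)F
Why: The Boekelheide rearrangement at room temperature (O-acylation, deprotonation of the 2-methyl group, [3,3]-shift) moves oxygen from nitrogen to the methyl carbon, and methanolysis frees the alcohol.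

Step 6
Reactants: 7 [4-(benzyloxy)-5-bromo-3-methoxypyridin-2-yl]methanol
Product: 8 4-(benzyloxy)-2-[(benzyloxy)methyl]-5-bromo-3-methoxypyridine
Conditions: NaH (1.2 equiv), BnBr (1.1 equiv), Bu4NI (cat.), THF/DMF, 0 °C → rt
Reagents that add atoms: benzyl bromide, BrCc1ccccc1
Why: Williamson ether synthesis on the primary alkoxide outpaces quaternisation of the flanked pyridine nitrogen.

Step 7
Reactants: 8 4-(benzyloxy)-2-[(benzyloxy)methyl]-5-bromo-3-methoxypyridine
Product: 9 4-(benzyloxy)-2-[(benzyloxy)methyl]-3-methoxy-5-(4,4,5,5-tetramethyl-1,3,2-dioxaborolan-2-yl)pyridine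
Conditions: B2pin2 (1.2 equiv), Pd(dppf)Cl2 (5 mol %), KOAc (3 equiv), 1,4-dioxane, 90 °C
Reagents that add atoms: bis(pinacolato)diboron, CC1(C)OB(OC1(C)C)B1OC(C)(C)C(C)(C)O1
Why: Miyaura borylation of the C5 bromide (oxidative addition, acetate-assisted transmetalation, reductive elimination) tolerates the ethers and gives a boronate that can be purified.

Step 8
Reactants: 10 nonanal; 11 triethyl phosphonoacetate
Product: 12 ethyl (E)-undec-2-enoate
Conditions: NaH (1.05 equiv), THF, 0 °C → rt
Reagents that add atoms: none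
Why: Horner–Wadsworth–Emmons olefination with the stabilised phosphonate anion gives the E-enoate.

Step 9
Reactants: 9 4-(benzyloxy)-2-[(benzyloxy)methyl]-3-methoxy-5-(4,4,5,5-tetramethyl-1,3,2-dioxaborolan-2-yl)pyridine; 12 ethyl (E)-undec-2-enoate
Product: 13 ethyl (3R)-3-{4-(benzyloxy)-6-[(benzyloxy)methyl]-5-methoxypyridin-3-yl}undecanoate
Conditions: Rh(acac)(C2H4)2 (3 mol %), (S)-BINAP (3.3 mol %), K3PO4 (1 equiv), 1,4-dioxane/H2O (10:1), 80 °C; 12 in excess (1.5 equiv)
Reagents that add atoms: none
Why: In this Hayashi–Miyaura asymmetric conjugate addition the aryl group passes from boron to rhodium and inserts into the E-enoate on its α-si face under control of (S)-BINAP, which sets C3 as R, and water releases the ester.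

Step 10
Reactants: 13 ethyl (3R)-3-{4-(benzyloxy)-6-[(benzyloxy)methyl]-5-methoxypyridin-3-yl}undecanoate; 14 methyl (triphenylphosphoranylidene)acetate
Product: 16 methyl (2E,5R)-5-{4-(benzyloxy)-6-[(benzyloxy)methyl]-5-methoxypyridin-3-yl}tridec-2-enoate, via aldehyde 15 (not isolated)
Conditions: i-Bu2AlH (1.2 equiv), toluene, −78 °C; then 14 (1.5 equiv), −78 °C → rt
Reagents that add atoms: none
Why: Partial reduction of the ester to the aluminium hemiacetal and Wittig olefination of the aldehyde released on warming add the two missing carbons, and the stereocentre, β to the carbonyl group, cannot epimerise.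

Step 11
Reactants: 16 methyl (2E,5R)-5-{4-(benzyloxy)-6-[(benzyloxy)methyl]-5-methoxypyridin-3-yl}tridec-2-enoate
Product: 18 (5R)-5-{4-(benzyloxy)-6-[(benzyloxy)methyl]-5-methoxypyridin-3-yl}tridecanoic acid, via saturated methyl ester 17 (not isolated)
Conditions: Cu(OAc)2·H2O (5 mol %), 1,2-bis(diphenylphosphino)benzene (5 mol %), (EtO)2MeSiH (2 equiv), t-BuOH (2 equiv), toluene, rt; then LiOH, THF/MeOH/H2O, rt; 1 M HCl to pH 5
Reagents that add atoms: lithium hydroxide, [Li+].[OH-]
Why: Copper hydride conjugate reduction saturates only the enoate double bond (benzyl ethers and the pyridine are inert to it, unlike under palladium and hydrogen), and saponification then gives the acid without touching C5.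

Step 12
Reactants: 18 (5R)-5-{4-(benzyloxy)-6-[(benzyloxy)methyl]-5-methoxypyridin-3-yl}tridecanoic acid; 19 N-hydroxyphthalimide
Product: 21 (5R)-4-(benzyloxy)-2-[(benzyloxy)methyl]-3-methoxy-5-octyl-5,6,7,8-tetrahydroquinoline, via N-acyloxyphthalimide 20 (not isolated)
Conditions: 19 (1.1 equiv), i-PrN=C=N-i-Pr (1.1 equiv), DMAP (cat.), CH2Cl2, rt; solvent change to DMSO (0.02 M); CF3CO2H (2 equiv), 4CzIPN [2,4,5,6-tetra(carbazol-9-yl)isophthalonitrile, 2 mol %], 450 nm LEDs, rt, N2
Reagents that add atoms: none
Why: The acid is turned in the flask into its N-acyloxyphthalimide 20; electron transfer from photoexcited 4CzIPN cleaves the N–O bond, CO2 is lost, and the primary C8 radical adds to C8a of the pyridine protonated by trifluoroacetic acid, after which proton loss and one-electron oxidation by the oxidised photocatalyst restore the aromatic ring. The closest known reaction type is the redox-neutral photoredox decarboxylative Minisci alkylation of pyridines with redox-active esters, run here intramolecularly. The ring closes in a six-membered ortho-fused mode (6-exo-trig with respect to the C8a=N1 bond, tether C4a–C5–C6–C7) and gives the carbocycle C4a–C5–C6–C7–C8–C8a. No stereocentre is formed: C8a returns to sp2, and C5, set in step 9, lies outside the reacting atoms and is not acidic under these conditions. The step needs attack at C8a and not ipso at C4; this is secured because C8a is the only hydrogen-bearing ring carbon, the position next to the protonated nitrogen is the most electrophilic, and an ipso adduct at the benzyloxy-bearing C4 cannot rearomatise and reverts. High dilution suppresses intermolecular alkylation, and the absence of a strong oxidant and of heat keeps both benzyl ethers and the acid-sensitive 4-benzyloxypyridinium intact.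

Step 13
Reactants: 21 (5R)-4-(benzyloxy)-2-[(benzyloxy)methyl]-3-methoxy-5-octyl-5,6,7,8-tetrahydroquinoline
Product: 22 (5R)-4-(benzyloxy)-2-[(benzyloxy)methyl]-3-methoxy-5-octyl-5,6,7,8-tetrahydroquinoline 1-oxide
Conditions: mCPBA (1.2 equiv), CH2Cl2, 0 °C → rt
Reagents that add atoms: 3-chloroperoxybenzoic acid, OOC(=O)c1cccc(Cl)c1
Why: Peracid N-oxidation of the electron-rich, now fully substituted pyridine is the only reaction open to the oxidant, since the ethers and the C5 stereocentre are inert to it.

Step 14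
Reactants: 22 (5R)-4-(benzyloxy)-2-[(benzyloxy)methyl]-3-methoxy-5-octyl-5,6,7,8-tetrahydroquinoline 1-oxide
Product: 23 (5R)-1-hydroxy-2-(hydroxymethyl)-3-methoxy-5-octyl-5,6,7,8-tetrahydroquinolin-4(1H)-one
Conditions: H2 (1 atm), 10% Pd/C, MeOH, rt
Reagents that add atoms: none
Why: Hydrogenolysis cleaves both benzyl ethers, the 4-benzyloxy N-oxide giving its 1-hydroxy-4-pyridone tautomer, whose hydroxamic-type N–O bond should survive at one atmosphere.

Step 15
Reactants: 23 (5R)-1-hydroxy-2-(hydroxymethyl)-3-methoxy-5-octyl-5,6,7,8-tetrahydroquinolin-4(1H)-one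
Product: 24 (5R)-2-(hydroxymethyl)-1,3-dimethoxy-5-octyl-5,6,7,8-tetrahydroquinolin-4(1H)-one
Conditions: MeI (1.2 equiv), K2CO3 (1.5 equiv), DMF, rt
Reagents that add atoms: iodomethane, CI
Why: O-Alkylation of the acidic N-hydroxypyridone (a vinylogous cyclic hydroxamic acid) should occur at the nitrogen-bound oxygen, the α-effect site of its anion, while the primary alcohol is not deprotonated by carbonate.

Compound list
1 | 3-methoxy-2-methylpyridin-4(1H)-one | Cc1[nH]ccc(=O)c1OC | starting material
2 | 5-bromo-3-methoxy-2-methylpyridin-4(1H)-one | Cc1[nH]cc(Br)c(=O)c1OC | intermediate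
3 | 5-bromo-4-chloro-3-methoxy-2-methylpyridine | Cc1ncc(Br)c(Cl)c1OC | intermediate
4 | 5-bromo-4-chloro-3-methoxy-2-methylpyridine 1-oxide | Cc1c(OC)c(Cl)c(Br)c[n+]1[O-] | intermediate
5 | 4-(benzyloxy)-5-bromo-3-methoxy-2-methylpyridine 1-oxide | Cc1c(OC)c(OCc2ccccc2)c(Br)c[n+]1[O-] | intermediate
6 | [4-(benzyloxy)-5-bromo-3-methoxypyridin-2-yl]methyl trifluoroacetate | COc1c(COC(=O)C(F)(F)F)ncc(Br)c1OCc1ccccc1 | intermediate
7 | [4-(benzyloxy)-5-bromo-3-methoxypyridin-2-yl]methanol | COc1c(CO)ncc(Br)c1OCc1ccccc1 | intermediate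
8 | 4-(benzyloxy)-2-[(benzyloxy)methyl]-5-bromo-3-methoxypyridine | COc1c(COCc2ccccc2)ncc(Br)c1OCc1ccccc1 | intermediate
9 | 4-(benzyloxy)-2-[(benzyloxy)methyl]-3-methoxy-5-(4,4,5,5-tetramethyl-1,3,2-dioxaborolan-2-yl)pyridine | COc1c(COCc2ccccc2)ncc(B2OC(C)(C)C(C)(C)O2)c1OCc1ccccc1 | intermediate
10 | nonanal | CCCCCCCCC=O | starting material
11 | triethyl phosphonoacetate | CCOC(=O)CP(=O)(OCC)OCC | starting material
12 | ethyl (E)-undec-2-enoate | CCCCCCCC/C=C/C(=O)OCC | intermediate
13 | ethyl (3R)-3-{4-(benzyloxy)-6-[(benzyloxy)methyl]-5-methoxypyridin-3-yl}undecanoate | CCCCCCCC[C@@H](c1cnc(COCc2ccccc2)c(OC)c1OCc1ccccc1)CC(=O)OCC | intermediate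
14 | methyl (triphenylphosphoranylidene)acetate | COC(=O)C=P(c1ccccc1)(c1ccccc1)c1ccccc1 | starting material
15 | (3R)-3-{4-(benzyloxy)-6-[(benzyloxy)methyl]-5-methoxypyridin-3-yl}undecanal | CCCCCCCC[C@@H](c1cnc(COCc2ccccc2)c(OC)c1OCc1ccccc1)CC=O | intermediate
16 | methyl (2E,5R)-5-{4-(benzyloxy)-6-[(benzyloxy)methyl]-5-methoxypyridin-3-yl}tridec-2-enoate | CCCCCCCC[C@@H](c1cnc(COCc2ccccc2)c(OC)c1OCc1ccccc1)C/C=C/C(=O)OC | intermediate
17 | methyl (5R)-5-{4-(benzyloxy)-6-[(benzyloxy)methyl]-5-methoxypyridin-3-yl}tridecanoate | CCCCCCCC[C@@H](c1cnc(COCc2ccccc2)c(OC)c1OCc1ccccc1)CCCC(=O)OC | intermediate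
18 | (5R)-5-{4-(benzyloxy)-6-[(benzyloxy)methyl]-5-methoxypyridin-3-yl}tridecanoic acid | CCCCCCCC[C@@H](c1cnc(COCc2ccccc2)c(OC)c1OCc1ccccc1)CCCC(=O)O | intermediate
19 | N-hydroxyphthalimide | O=C1c2ccccc2C(=O)N1O | starting material
20 | 1,3-dioxoisoindolin-2-yl (5R)-5-{4-(benzyloxy)-6-[(benzyloxy)methyl]-5-methoxypyridin-3-yl}tridecanoate | CCCCCCCC[C@@H](c1cnc(COCc2ccccc2)c(OC)c1OCc1ccccc1)CCCC(=O)ON1C(=O)c2ccccc2C1=O | intermediate
21 | (5R)-4-(benzyloxy)-2-[(benzyloxy)methyl]-3-methoxy-5-octyl-5,6,7,8-tetrahydroquinoline | CCCCCCCC[C@@H]1CCCc2nc(COCc3ccccc3)c(OC)c(OCc3ccccc3)c12 | intermediate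
22 | (5R)-4-(benzyloxy)-2-[(benzyloxy)methyl]-3-methoxy-5-octyl-5,6,7,8-tetrahydroquinoline 1-oxide | CCCCCCCC[C@@H]1CCCc2c1c(OCc1ccccc1)c(OC)c(COCc1ccccc1)[n+]2[O-] | intermediate
23 | (5R)-1-hydroxy-2-(hydroxymethyl)-3-methoxy-5-octyl-5,6,7,8-tetrahydroquinolin-4(1H)-one | CCCCCCCC[C@@H]1CCCc2c1c(=O)c(OC)c(CO)n2O | intermediate
24 | (5R)-2-(hydroxymethyl)-1,3-dimethoxy-5-octyl-5,6,7,8-tetrahydroquinolin-4(1H)-one | CCCCCCCC[C@@H]1CCCc2c1c(=O)c(OC)c(CO)n2OC | target

Total step count: 15. Longest linear sequence: 14 steps (1 to 24 through steps 1–7 and 9–15; step 8 is a one-step side branch).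

Steps most likely to fail

Step 12. The C8 radical may be quenched by hydrogen capture or lost before it closes onto the electron-rich 4-alkoxypyridinium, and the activation in the flask may stay incomplete. The fallback forms the same C8–C8a bond by a two-electron cross-coupling; it sets out from 13 and comes back at 21. Ester 13 is reduced with i-Bu2AlH to aldehyde 15, which is methylenated in the same flask with Ph3P=CH2 to 4-(benzyloxy)-2-[(benzyloxy)methyl]-5-[(4R)-dodec-1-en-4-yl]-3-methoxypyridine F1. One equivalent of mCPBA at 0 °C, where the pyridine nitrogen reacts before the monosubstituted alkene, gives 4-(benzyloxy)-2-[(benzyloxy)methyl]-5-[(4R)-dodec-1-en-4-yl]-3-methoxypyridine 1-oxide F2. Oxalyl chloride and Et3N then chlorinate the only free carbon next to nitrogen with loss of the N-oxide oxygen, giving 4-(benzyloxy)-2-[(benzyloxy)methyl]-6-chloro-5-[(4R)-dodec-1-en-4-yl]-3-methoxypyridine F3. Hydroboration with 9-BBN gives the primary alkylborane 9-[(4S)-4-{4-(benzyloxy)-6-[(benzyloxy)methyl]-2-chloro-5-methoxypyridin-3-yl}dodecyl]-9-borabicyclo[3.3.1]nonane F4 (the descriptor changes by priority only). Without isolation, F4 is closed to 21 by intramolecular B-alkyl Suzuki–Miyaura coupling (Pd(dppf)Cl2, aq. K3PO4, THF/DMF, 60 °C).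

Step 9. The ortho-alkoxy pyridyl boronate may protodeboronate, the pyridine nitrogen may inhibit rhodium, and facial discrimination may be insufficient. The fallback reverses the polarity; it sets out from 8 and comes back at 13. A Heck reaction of bromide 8 with ethyl acrylate (Pd(OAc)2, P(o-tol)3, Et3N, DMF, 100 °C) gives ethyl (2E)-3-{4-(benzyloxy)-6-[(benzyloxy)methyl]-5-methoxypyridin-3-yl}prop-2-enoate F5. Copper-catalysed asymmetric conjugate addition of n-octylmagnesium bromide (CuI, Tol-BINAP, t-BuOMe, −40 °C) then delivers 13, with the cheap nucleophile in excess. The ligand antipode is the one that gives the 3R ester, to be confirmed against 13 from the main route.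

Step 15. The ambident anion may be alkylated in part at the C4 oxygen, and over-reduction of the N–O bond in step 14 would feed the same problem. The fallback fixes the methyl group on the N-oxide oxygen before the C4 oxygen is freed; it sets out from 22 and comes back at 24. MeOTf (CH2Cl2, 0 °C) O-methylates N-oxide 22 to (5R)-4-(benzyloxy)-2-[(benzyloxy)methyl]-1,3-dimethoxy-5-octyl-5,6,7,8-tetrahydroquinolin-1-ium trifluoromethanesulfonate F6. BCl3 with pentamethylbenzene (CH2Cl2, −78 → 0 °C) then removes both benzyl groups, the 4-benzyloxy group of the pyridinium being an activated benzyl donor, and gives 24 directly.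

Further compounds
F1 | step 12 | 4-(benzyloxy)-2-[(benzyloxy)methyl]-5-[(4R)-dodec-1-en-4-yl]-3-methoxypyridine | CCCCCCCC[C@@H](c1cnc(COCc2ccccc2)c(OC)c1OCc1ccccc1)CC=C
F2 | step 12 | 4-(benzyloxy)-2-[(benzyloxy)methyl]-5-[(4R)-dodec-1-en-4-yl]-3-methoxypyridine 1-oxide | CCCCCCCC[C@@H](c1c[n+]([O-])c(COCc2ccccc2)c(OC)c1OCc1ccccc1)CC=C
F3 | step 12 | 4-(benzyloxy)-2-[(benzyloxy)methyl]-6-chloro-5-[(4R)-dodec-1-en-4-yl]-3-methoxypyridine | CCCCCCCC[C@@H](c1c(Cl)nc(COCc2ccccc2)c(OC)c1OCc1ccccc1)CC=C
F4 | step 12 | 9-[(4S)-4-{4-(benzyloxy)-6-[(benzyloxy)methyl]-2-chloro-5-methoxypyridin-3-yl}dodecyl]-9-borabicyclo[3.3.1]nonane | CCCCCCCC[C@@H](c1c(Cl)nc(COCc2ccccc2)c(OC)c1OCc1ccccc1)CCCB1C2CCCC1CCC2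
F5 | step 9 | ethyl (2E)-3-{4-(benzyloxy)-6-[(benzyloxy)methyl]-5-methoxypyridin-3-yl}prop-2-enoate | CCOC(=O)/C=C/c1cnc(COCc2ccccc2)c(OC)c1OCc1ccccc1
F6 | step 15 | (5R)-4-(benzyloxy)-2-[(benzyloxy)methyl]-1,3-dimethoxy-5-octyl-5,6,7,8-tetrahydroquinolin-1-ium trifluoromethanesulfonate | CCCCCCCC[C@@H]1CCCc2c1c(OCc1ccccc1)c(OC)c(COCc1ccccc1)[n+]2OC.[O-]S(=O)(=O)C(F)(F)F
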